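**Retrosynthetic overview**

1. Target 21 is kaempferol with an (S)-lavandulyl chain on C8. The last operations are removal of three MOM ethers and oxygenation of C3 (lithiation, borylation, oxidation) of the 8-lavandulylflavone 17.
2. Ring C (O1, C2, C3, C4) is the only ring formed. It is cut at C4a–C4, C4–C3 and O1–C2 into iodophenol 12, carbon monoxide 15 and arylacetylene 14; rings A and B are bought.
3. The strategy rests on the fusion of ring C to the tri-oxygenated ring A across C4a–C8a. The chain ends on C8 and not C6 only if the oxygen beside the chain becomes O1. In 12 that oxygen is the only free hydroxyl and iodine sits on the one carbon next to it.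
4. 12 is built on a phloroglucinol whose unique oxygen carries a diethylcarbamate. Two carbamate-directed ortho-lithiations place first the chain (aryl iodide, then Negishi coupling with the zinc reagent from (R)-lavandulol) and then the iodine on the two carbons flanking that oxygen, so no late selective protection is needed.
5. The single stereocentre is bought with (R)-lavandulol and is never a reacting centre.

Key step: step 9

Assumption: (R)-lavandulol of high enantiomeric purity is used as bought. Its stereocentre keeps the same spatial arrangement throughout; the descriptor changes from R (alcohol, iodide, zinc reagent) to S (all aryl compounds) only through CIP priorities. Abbreviations: lavandulyl = 5-methyl-2-(prop-1-en-2-yl)hex-4-en-1-yl; MOM = methoxymethyl.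

**Route**

Step 1
Reactants: 1 (R)-lavandulol
Product: 2 (R)-lavandulyl iodide [(3R)-3-(iodomethyl)-2,6-dimethylhepta-1,5-diene]
Conditions: PPh3, I2, imidazole, CH2Cl2, 0 °C → rt
Reagents that add atoms: iodine (II)
Why: Appel-type iodination proceeds through the alkoxyphosphonium ion with SN2 displacement at the primary CH2, so the neighbouring stereocentre is not touched and the neutral conditions leave both alkenes alone.

Step 2
Reactants: 3 phloroglucinol
Product: 4 3,5-bis(methoxymethoxy)phenol
Conditions: MOMCl (2.0 equiv), i-Pr2NEt (2.2 equiv), THF, 0 °C → rt; chromatography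
Reagents that add atoms: chloromethyl methyl ether (COCCl)
Why: O-alkylation of the symmetrical triol with two equivalents of MOMCl is a statistical desymmetrisation that should give the bis-ether as the main component, separable from mono- and tris-ethers, and it is placed first so that its modest efficiency costs only cheap material.

Step 3
Reactants: 4 3,5-bis(methoxymethoxy)phenol
Product: 5 3,5-bis(methoxymethoxy)phenyl N,N-diethylcarbamate
Conditions: Et2NCOCl, K2CO3, MeCN, reflux
Reagents that add atoms: N,N-diethylcarbamoyl chloride (CCN(CC)C(Cl)=O)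
Why: Base-mediated O-carbamoylation (acyl substitution) of the single free phenol marks the unique oxygen, the future O1, with the strongest oxygen-based directing group for ortho-metalation.

Step 4
Reactants: 5 3,5-bis(methoxymethoxy)phenyl N,N-diethylcarbamate
Product: 7 2-iodo-3,5-bis(methoxymethoxy)phenyl N,N-diethylcarbamate, via 2-lithioaryl carbamate 6 (not isolated)
Conditions: s-BuLi, TMEDA, THF, −78 °C; then I2, −78 °C → rt
Reagents that add atoms: iodine (II)
Why: Directed ortho-metalation, in which s-BuLi/TMEDA complexes to the carbamate (a stronger director than a MOM ether) and removes the proton on C2 between the carbamate and a MOM ether (the two such positions are equivalent), and iodine traps the aryllithium at −78 °C before anionic ortho-Fries rearrangement can set in.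

Step 5
Reactants: 2 (R)-lavandulyl iodide; 7 2-iodo-3,5-bis(methoxymethoxy)phenyl N,N-diethylcarbamate
Product: 9 2-[(2S)-lavandulyl]-3,5-bis(methoxymethoxy)phenyl N,N-diethylcarbamate, via lavandulylzinc iodide 8 (not isolated)
Conditions: 2, Zn dust (BrCH2CH2Br/TMSCl-activated), LiCl, THF, 40 °C; then 7, Pd(OAc)2 (3 mol %), SPhos (6 mol %), THF, rt → 50 °C
Reagents that add atoms: none
Why: Negishi sp3–sp2 cross-coupling, in which zinc inserts into the primary C–I bond and a Pd/SPhos catalyst of the kind known to join primary alkylzinc halides to di-ortho-substituted aryl halides forms the aryl–CH2 bond with reductive elimination ahead of β-hydride elimination and without involving the β-stereocentre; cross-coupling is used because the unactivated, β-branched homoallylic halide is unsuited to direct C-alkylation of a phenol.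

Step 6
Reactants: 9 2-[(2S)-lavandulyl]-3,5-bis(methoxymethoxy)phenyl N,N-diethylcarbamate
Product: 11 2-iodo-6-[(2S)-lavandulyl]-3,5-bis(methoxymethoxy)phenyl N,N-diethylcarbamate, via 6-lithioaryl carbamate 10 (not isolated)
Conditions: s-BuLi, TMEDA, THF, −78 °C; then I2, −78 °C → rt
Reagents that add atoms: iodine (II)
Why: Second carbamate-directed ortho-metalation, in which the only remaining position ortho to the carbamate (also ortho to a MOM ether) is lithiated in preference to the position between the two MOM ethers and to the benzylic and allylic C–H bonds, which react slowly at −78 °C, so that iodine lands on the second carbon flanking the carbamate oxygen.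

Step 7
Reactants: 11 2-iodo-6-[(2S)-lavandulyl]-3,5-bis(methoxymethoxy)phenyl N,N-diethylcarbamate
Product: 12 2-iodo-6-[(2S)-lavandulyl]-3,5-bis(methoxymethoxy)phenol
Conditions: KOH, EtOH/H2O, reflux; then aq. NH4Cl
Reagents that add atoms: none
Why: Alkaline hydrolysis of the aryl carbamate (acyl substitution at the carbonyl, then loss of carbonate and diethylamine) frees only the oxygen flanked by chain and iodine, while MOM acetals, the aryl iodide and the diene are inert to hydroxide.

Step 8
Reactants: 13 4-ethynylphenol
Product: 14 1-ethynyl-4-(methoxymethoxy)benzene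
Conditions: MOMCl, i-Pr2NEt, CH2Cl2, 0 °C → rt
Reagents that add atoms: chloromethyl methyl ether (COCCl)
Why: Standard MOM ether formation (O-alkylation with amine base) gives ring B the same protecting group as ring A and removes an acidic OH that would interfere with the later C3 lithiation.

Step 9
Reactants: 12 2-iodo-6-[(2S)-lavandulyl]-3,5-bis(methoxymethoxy)phenol; 14 1-ethynyl-4-(methoxymethoxy)benzene; 15 carbon monoxide
Product: 17 8-[(2S)-lavandulyl]-5,7-bis(methoxymethoxy)-2-[4-(methoxymethoxy)phenyl]-4H-chromen-4-one, via o-hydroxyaryl ynone 16 (not isolated)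
Conditions: PdCl2(dppf) (5 mol %), CO (20 bar), Et2NH, 100 °C
Reagents that add atoms: none
Why: Pd(0) inserts into the C–I bond of 12, CO insertion gives the aroylpalladium species, and copper-free coupling with the terminal alkyne 14 (amine as base) gives the o-hydroxyaryl ynone 16; diethylamine then brings about conjugate addition of the neighbouring phenoxide to the ynone. The closest known reaction type is the palladium-catalysed carbonylative Sonogashira annulation of o-iodophenols with terminal alkynes to flavones. Ring C closes in the 6-endo-dig mode (O1 onto C2), the C4a–C4 and C4–C3 bonds having been made in the coupling. No stereocentre is formed, and the neutral-to-basic medium at 100 °C (well below Cope rearrangement temperatures for the 1,5-diene) should leave the lavandulyl centre, the MOM ethers and both alkenes untouched. Two selectivities are needed: 6-endo closure to the chromone instead of 5-exo closure to an aurone, which a secondary-amine medium is known to favour, and placement of the chain at C8 and not C6, which the substrate fixes because iodine has a single hydroxyl neighbour (the other is a MOM ether) and that hydroxyl is the one beside the chain. The two ortho substituents slow oxidative addition but also disfavour the non-carbonylative coupling, and CO pressure keeps acylation ahead of direct alkynylation.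

Step 10
Reactants: 17 8-[(2S)-lavandulyl]-5,7-bis(methoxymethoxy)-2-[4-(methoxymethoxy)phenyl]-4H-chromen-4-one
Product: 20 3-hydroxy-8-[(2S)-lavandulyl]-5,7-bis(methoxymethoxy)-2-[4-(methoxymethoxy)phenyl]-4H-chromen-4-one, via 3-lithioflavone 18 (not isolated), via 3-(dimethoxyboryl)flavone 19 (not isolated)
Conditions: LDA, THF, −78 °C; B(OMe)3, −78 → 0 °C; then AcOH, 30% H2O2, 0 °C → rt
Reagents that add atoms: hydrogen peroxide (OO)
Why: Known flavone-to-flavonol sequence, in which LDA removes the C3–H (acidified by the adjacent C4 carbonyl, which also holds the lithium), the vinyllithium is trapped as the borate, and buffered hydrogen peroxide converts C–B into C–OH by 1,2-migration under conditions where isolated alkenes and MOM ethers do not react.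

Step 11
Reactants: 20 3-hydroxy-8-[(2S)-lavandulyl]-5,7-bis(methoxymethoxy)-2-[4-(methoxymethoxy)phenyl]-4H-chromen-4-one
Product: 21 3,5,7-trihydroxy-2-(4-hydroxyphenyl)-8-[(2S)-lavandulyl]-4H-chromen-4-one (8-lavandulylkaempferol, CNP0185677.2)
Conditions: conc. HCl (few equiv), MeOH/THF, 40 °C
Reagents that add atoms: none
Why: Acid-catalysed acetal solvolysis (transacetalisation of the three MOM ethers to dimethoxymethane) with dilute HCl at mild temperature, as used for prenylated polyphenols, should stop short of protonating the side-chain alkenes or adding the 7-OH to the isopropenyl group.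

**Compound list**

1 | (R)-lavandulol, (2R)-5-methyl-2-(prop-1-en-2-yl)hex-4-en-1-ol | C=C(C)[C@@H](CC=C(C)C)CO | starting material
2 | (R)-lavandulyl iodide, (3R)-3-(iodomethyl)-2,6-dimethylhepta-1,5-diene | C=C(C)[C@@H](CC=C(C)C)CI | intermediate
3 | phloroglucinol | Oc1cc(O)cc(O)c1 | starting material
4 | 3,5-bis(methoxymethoxy)phenol | COCOc1cc(O)cc(OCOC)c1 | intermediate
5 | 3,5-bis(methoxymethoxy)phenyl N,N-diethylcarbamate | CCN(CC)C(=O)Oc1cc(OCOC)cc(OCOC)c1 | intermediate
6 | 2-lithio-3,5-bis(methoxymethoxy)phenyl N,N-diethylcarbamate (not isolated) | CCN(CC)C(=O)Oc1cc(OCOC)cc(OCOC)c1[Li] | intermediate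
7 | 2-iodo-3,5-bis(methoxymethoxy)phenyl N,N-diethylcarbamate | CCN(CC)C(=O)Oc1cc(OCOC)cc(OCOC)c1I | intermediate
8 | [(2R)-5-methyl-2-(prop-1-en-2-yl)hex-4-en-1-yl]zinc iodide (not isolated) | C=C(C)[C@@H](CC=C(C)C)C[Zn]I | intermediate
9 | 3,5-bis(methoxymethoxy)-2-[(2S)-5-methyl-2-(prop-1-en-2-yl)hex-4-en-1-yl]phenyl N,N-diethylcarbamate | C=C(C)[C@@H](CC=C(C)C)Cc1c(OC(=O)N(CC)CC)cc(OCOC)cc1OCOC | intermediate
10 | 2-lithio-3,5-bis(methoxymethoxy)-6-[(2S)-5-methyl-2-(prop-1-en-2-yl)hex-4-en-1-yl]phenyl N,N-diethylcarbamate (not isolated) | C=C(C)[C@@H](CC=C(C)C)Cc1c(OC(=O)N(CC)CC)c([Li])c(OCOC)cc1OCOC | intermediate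
11 | 2-iodo-3,5-bis(methoxymethoxy)-6-[(2S)-5-methyl-2-(prop-1-en-2-yl)hex-4-en-1-yl]phenyl N,N-diethylcarbamate | C=C(C)[C@@H](CC=C(C)C)Cc1c(OC(=O)N(CC)CC)c(I)c(OCOC)cc1OCOC | intermediate
12 | 2-iodo-3,5-bis(methoxymethoxy)-6-[(2S)-5-methyl-2-(prop-1-en-2-yl)hex-4-en-1-yl]phenol | C=C(C)[C@@H](CC=C(C)C)Cc1c(O)c(I)c(OCOC)cc1OCOC | intermediate
13 | 4-ethynylphenol | C#Cc1ccc(O)cc1 | starting material
14 | 1-ethynyl-4-(methoxymethoxy)benzene | C#Cc1ccc(OCOC)cc1 | intermediate
15 | carbon monoxide | [C-]#[O+] | starting material
16 | 1-{2-hydroxy-4,6-bis(methoxymethoxy)-3-[(2S)-5-methyl-2-(prop-1-en-2-yl)hex-4-en-1-yl]phenyl}-3-[4-(methoxymethoxy)phenyl]prop-2-yn-1-one (not isolated) | C=C(C)[C@@H](CC=C(C)C)Cc1c(O)c(C(=O)C#Cc2ccc(OCOC)cc2)c(OCOC)cc1OCOC | intermediate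
17 | 5,7-bis(methoxymethoxy)-2-[4-(methoxymethoxy)phenyl]-8-[(2S)-5-methyl-2-(prop-1-en-2-yl)hex-4-en-1-yl]-4H-chromen-4-one | C=C(C)[C@@H](CC=C(C)C)Cc1c(OCOC)cc(OCOC)c2c(=O)cc(-c3ccc(OCOC)cc3)oc12 | intermediate
18 | 3-lithio derivative of 17 (not isolated) | C=C(C)[C@@H](CC=C(C)C)Cc1c(OCOC)cc(OCOC)c2c(=O)c([Li])c(-c3ccc(OCOC)cc3)oc12 | intermediate
19 | 3-(dimethoxyboryl) derivative of 17 (not isolated) | C=C(C)[C@@H](CC=C(C)C)Cc1c(OCOC)cc(OCOC)c2c(=O)c(B(OC)OC)c(-c3ccc(OCOC)cc3)oc12 | intermediate
20 | 3-hydroxy-5,7-bis(methoxymethoxy)-2-[4-(methoxymethoxy)phenyl]-8-[(2S)-5-methyl-2-(prop-1-en-2-yl)hex-4-en-1-yl]-4H-chromen-4-one | C=C(C)[C@@H](CC=C(C)C)Cc1c(OCOC)cc(OCOC)c2c(=O)c(O)c(-c3ccc(OCOC)cc3)oc12 | intermediate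
21 | 3,5,7-trihydroxy-2-(4-hydroxyphenyl)-8-[(2S)-5-methyl-2-(prop-1-en-2-yl)hex-4-en-1-yl]-4H-chromen-4-one | C=C(C)[C@@H](CC=C(C)C)Cc1c(O)cc(O)c2c(=O)c(O)c(-c3ccc(O)cc3)oc12 | target

**Step count**

Total step count: 11.
Longest linear sequence: 9 steps (3 → 4 → 5 → 7 → 9 → 11 → 12 → 17 → 20 → 21; steps 2–7 and 9–11).

**Steps most likely to fail, with fallbacks**

Step 9 (key step). Oxidative addition and CO insertion at the doubly ortho-substituted, electron-rich C–I bond may be slow. Aminocarbonylation by diethylamine, direct alkynylation without CO, or 5-exo closure could then compete. The fallback sets out from 12 and 14 and builds the same ynone by polar acylation instead of carbonylation. Alkyne 14 is deprotonated (n-BuLi, THF, −78 °C) to the lithium acetylide F1 and acylated with N-methoxy-N-methylcarbamoyl chloride to the Weinreb ynamide F2. Iodophenol 12 is treated with n-BuLi (2.2 equiv, THF, −78 °C; O–H deprotonation, then iodine–lithium exchange) to give the dilithio phenoxide F3, which is acylated by F2 to give the ynone 16 after work-up. Compound 16 is closed with Et2NH in EtOH (6-endo oxa-Michael), and the route is rejoined at 17.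

Step 5. Transmetalation onto the hindered arylpalladium species may be sluggish, so that β-hydride elimination or protodezincation takes over. Radical intermediates of the zinc insertion could also rearrange (homoallyl/cyclopropylcarbinyl) and erode configurational purity. The fallback sets out from 2 and replaces zinc by boron. Iodide 2 undergoes iodine–lithium exchange (t-BuLi, 2.1 equiv, Et2O, −78 °C) to lavandulyllithium F4, which is captured with B-methoxy-9-BBN as the lithium borinate ate complex F5. This is coupled with 7 under B-alkyl Suzuki–Miyaura conditions (PdCl2(dppf), aq. K3PO4, DMF, rt → 50 °C), rejoining the route at 9.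

Step 10. The boron intermediate may protodeboronate, or the peroxide treatment may attack the side-chain alkenes, so that oxygen is not delivered cleanly to C3. The fallback sets out from 17. The lithio species 18 is generated as before (LDA, THF, −78 °C) and oxygenated directly with bis(trimethylsilyl) peroxide, an electrophilic oxygen source for aryl- and vinyllithiums, to give the 3-(trimethylsilyloxy)flavone F6. The silyl group is removed with K2CO3 in MeOH, rejoining the route at 20.

**Further compounds**

F1 | step 9 | lithium [4-(methoxymethoxy)phenyl]acetylide | [Li]C#Cc1ccc(OCOC)cc1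
F2 | step 9 | N-methoxy-N-methyl-3-[4-(methoxymethoxy)phenyl]prop-2-ynamide | CON(C)C(=O)C#Cc1ccc(OCOC)cc1
F3 | step 9 | lithium 2-lithio-3,5-bis(methoxymethoxy)-6-[(2S)-5-methyl-2-(prop-1-en-2-yl)hex-4-en-1-yl]phenoxide | C=C(C)[C@@H](CC=C(C)C)Cc1c(O[Li])c([Li])c(OCOC)cc1OCOC
F4 | step 5 | lavandulyllithium (configuration of 2 retained) | C=C(C)[C@@H](CC=C(C)C)C[Li]
F5 | step 5 | lithium B-lavandulyl-B-methoxy-9-borabicyclo[3.3.1]nonane ate complex (configuration of 2 retained) | C=C(C)[C@@H](CC=C(C)C)C[B-]1(OC)C2CCCC1CCC2.[Li+]
F6 | step 10 | 5,7-bis(methoxymethoxy)-2-[4-(methoxymethoxy)phenyl]-8-[(2S)-5-methyl-2-(prop-1-en-2-yl)hex-4-en-1-yl]-3-(trimethylsilyloxy)-4H-chromen-4-one | C=C(C)[C@@H](CC=C(C)C)Cc1c(OCOC)cc(OCOC)c2c(=O)c(O[Si](C)(C)C)c(-c3ccc(OCOC)cc3)oc12
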